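## Retrosynthetic overview

1. The C40 skeleton is cut at C11'=C12' (Wittig) into fragment B, the C15 acetylenic phosphonium salt 29, and the C25 apo-aldehyde 15; 15 is cut at C11=C12 (Wittig) into fragment A, the C15 triol phosphonium salt 11, and the C10 dialdehyde 12.
2. Ring A (C1–C6, the 3,5,6-triol ring) is never closed: it is taken intact from (4R,6R)-actinol 1. The chain is attached by a Heck reaction; C5 and C6 are set by 3-OH-directed epoxidation and invertive hydrolysis at C5.
3. Ring B (C1'–C6', the acetylenic cyclohexene) is the only ring of the skeleton that is closed, and it is closed last (step 15): acid-mediated ring enlargement (cyclopropylcarbinyl to homoallyl) of the 2-ethynylbicyclo[3.1.0]hexan-2-ol 24, made from 2-methylcyclopent-2-enone 16.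
4. Enabling feature: in ring B the carbinol C3' is homoallylic to the tetrasubstituted C5'=C6' bond (C3'–C4'–C5'=C6'), C6' carries the alkyne, and both ring neighbours of C6' are fully substituted (quaternary C1', methyl-bearing C5'). C3'–C5' can therefore be stored as a cyclopropane bond and C6' as a propargylic carbinol whose cation can only open that bond, with water entering anti at C3'.
5. Order of ring events: ring A present from the start; temporary epoxide (step 5); temporary cyclopropane on a cyclopentane (step 11); ring B (step 15). The chirality of ring B comes from one CBS reduction relayed by a directed Simmons–Smith reaction.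

Key step: step 15

Remark: compound 1, (4R,6R)-actinol, is assumed to be a purchasable enantiopure building block; locants in the comments are carotenoid locants (primed for the acetylenic half, ring B) unless a compound's own systematic locants are named.

## Route

Step 1
Reactants: 1 (4R,6R)-4-hydroxy-2,2,6-trimethylcyclohexan-1-one (actinol)
Product: 2 (4R,6R)-4-[(tert-butyldimethylsilyl)oxy]-2,2,6-trimethylcyclohexan-1-one
Conditions: TBSCl, imidazole, DMF, 25 °C
Reagents that add atoms: tert-butyldimethylsilyl chloride, CC(C)(C)[Si](C)(C)Cl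
Why: Imidazole-promoted silyl ether formation protects the carbinol of 1 so that the enolate chemistry of step 2 is possible, and no stereocentre is touched.

Step 2
Reactants: 2 (4R,6R)-4-[(tert-butyldimethylsilyl)oxy]-2,2,6-trimethylcyclohexan-1-one
Product: 4 (4R)-4-[(tert-butyldimethylsilyl)oxy]-2,6,6-trimethylcyclohex-1-en-1-yl trifluoromethanesulfonate, via lithium enolate 3 (not isolated)
Conditions: LiN(i-Pr)2, THF, −78 °C; then PhNTf2, −78 → 0 °C
Reagents that add atoms: N-phenylbis(trifluoromethanesulfonimide), O=S(=O)(N(c1ccccc1)S(=O)(=O)C(F)(F)F)C(F)(F)F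
Why: Only one α-carbon of 2 (the CHMe carbon) carries hydrogen, the other being quaternary, so deprotonation and O-sulfonylation of enolate 3 (enol triflate formation) can give a single regioisomer, and the CHMe stereocentre is erased on purpose.

Step 3
Reactants: 4 (4R)-4-[(tert-butyldimethylsilyl)oxy]-2,6,6-trimethylcyclohex-1-en-1-yl trifluoromethanesulfonate; 5 but-3-en-2-one
Product: 6 (3E)-4-[(4R)-4-[(tert-butyldimethylsilyl)oxy]-2,6,6-trimethylcyclohex-1-en-1-yl]but-3-en-2-one
Conditions: Pd(OAc)2 (cat.), PPh3, Et3N, DMF, 70 °C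
Reagents that add atoms: none
Why: Heck reaction of the alkenyl triflate with the electron-poor terminal alkene (oxidative addition to zerovalent palladium, syn carbopalladation at the unsubstituted carbon, syn β-hydride elimination) should give the E-configured dienone, that is the C7=C8 bond.

Step 4
Reactants: 6 (3E)-4-[(4R)-4-[(tert-butyldimethylsilyl)oxy]-2,6,6-trimethylcyclohex-1-en-1-yl]but-3-en-2-one
Product: 7 (3E)-4-[(4R)-4-hydroxy-2,6,6-trimethylcyclohex-1-en-1-yl]but-3-en-2-one
Conditions: HF·pyridine, THF, 0 → 25 °C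
Reagents that add atoms: none
Why: Fluoride-mediated cleavage of the silyl ether frees the C3 hydroxyl that has to direct the next step, and the dienone is inert to HF·pyridine.

Step 5
Reactants: 7 (3E)-4-[(4R)-4-hydroxy-2,6,6-trimethylcyclohex-1-en-1-yl]but-3-en-2-one
Product: 8 (3E)-4-[(1R,4S,6S)-4-hydroxy-2,2,6-trimethyl-7-oxabicyclo[4.1.0]heptan-1-yl]but-3-en-2-one
Conditions: VO(acac)2 (cat.), t-BuOOH, CH2Cl2, 0 → 25 °C
Reagents that add atoms: tert-butyl hydroperoxide, CC(C)(C)OO
Why: Vanadium-catalysed hydroxyl-directed epoxidation of a homoallylic alcohol delivers the oxygen to the electron-rich tetrasubstituted C5=C6 bond on the face of the C3 hydroxyl (this sets C5 and C6 as the epoxide cis to 3-OH) and leaves the electron-poor C7=C8 bond alone.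

Step 6
Reactants: 8 (3E)-4-[(1R,4S,6S)-4-hydroxy-2,2,6-trimethyl-7-oxabicyclo[4.1.0]heptan-1-yl]but-3-en-2-one
Product: 9 (3E)-4-[(1R,2R,4S)-1,2,4-trihydroxy-2,6,6-trimethylcyclohexyl]but-3-en-2-one
Conditions: HClO4 (cat.), THF/H2O, 0 → 25 °C
Reagents that add atoms: water, O
Why: Acid-catalysed hydrolytic opening of the epoxide (closest known case: 5,6-epoxy-β-ionone to its trans-5,6-glycol) should occur by attack of water at the tertiary C5 with inversion, because positive charge at C6 would be conjugated to the electron-poor enone, so C5 becomes (R) and the untouched C6–O bond keeps C6 (R).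

Step 7
Reactants: 9 (3E)-4-[(1R,2R,4S)-1,2,4-trihydroxy-2,6,6-trimethylcyclohexyl]but-3-en-2-one
Product: 10 (1R,2R,4S)-1-[(1E)-3-hydroxy-3-methylpenta-1,4-dien-1-yl]-2,6,6-trimethylcyclohexane-1,2,4-triol (both epimers at the new carbinol)
Conditions: CH2=CHMgBr (excess), THF, −20 → 0 °C; aq. NH4Cl
Reagents that add atoms: vinylmagnesium bromide, C=C[Mg]Br
Why: Grignard 1,2-addition of the vinyl group to the enone carbonyl (three further equivalents are consumed by the hydroxyls) builds C10 and C11, and the new carbinol centre needs no control because step 8 destroys it.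

Step 8
Reactants: 10 (1R,2R,4S)-1-[(1E)-3-hydroxy-3-methylpenta-1,4-dien-1-yl]-2,6,6-trimethylcyclohexane-1,2,4-triol
Product: 11 [(2E,4E)-3-methyl-5-[(1R,2R,4S)-1,2,4-trihydroxy-2,6,6-trimethylcyclohexyl]penta-2,4-dien-1-yl]triphenylphosphonium bromide
Conditions: PPh3·HBr, MeOH, 0 → 25 °C
Reagents that add atoms: triphenylphosphine hydrobromide, [PH+](c1ccccc1)(c1ccccc1)c1ccccc1.[Br-]
Why: Acid ionises the tertiary doubly allylic carbinol and triphenylphosphine captures the pentadienyl cation at its unhindered terminus C11 (allylic transposition to an allylic phosphonium salt), which should settle in the thermodynamically preferred 7E,9E geometry while the ring hydroxyls, not being doubly allylic, stay in place.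

Step 9
Reactants: 11 [(2E,4E)-3-methyl-5-[(1R,2R,4S)-1,2,4-trihydroxy-2,6,6-trimethylcyclohexyl]penta-2,4-dien-1-yl]triphenylphosphonium bromide; 12 (2E,4E,6E)-2,7-dimethylocta-2,4,6-trienedial
Product: 15 (2E,4E,6E,8E,10E,12E)-2,7,11-trimethyl-13-[(1R,2R,4S)-1,2,4-trihydroxy-2,6,6-trimethylcyclohexyl]trideca-2,4,6,8,10,12-hexaenal, via ylide 13 (not isolated), via 8Z isomer 14 (not isolated)
Conditions: NaOMe, MeOH/CH2Cl2, 0 → 25 °C (12 in excess); then EtOAc, reflux
Reagents that add atoms: none
Why: Wittig reaction of ylide 13 with one formyl group of 12 (excess 12 suppresses the double reaction) forms C11=C12, and the sterically hindered Z isomer 14 should relax thermally to the all-E aldehyde.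

Step 10
Reactants: 16 2-methylcyclopent-2-en-1-one
Product: 17 (1R)-2-methylcyclopent-2-en-1-ol
Conditions: (S)-2-methyl-CBS-oxazaborolidine (cat.), BH3·SMe2, THF, −20 °C
Reagents that add atoms: none
Why: CBS reduction, in which the oxazaborolidine–borane complex distinguishes the alkenyl flank from the CH2 flank of the ketone, should give the (R)-allylic alcohol and thereby sets the only stereocentre from which ring B is derived.

Step 11
Reactants: 17 (1R)-2-methylcyclopent-2-en-1-ol
Product: 18 (1S,2R,5R)-1-methylbicyclo[3.1.0]hexan-2-ol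
Conditions: Et2Zn, CH2I2, CH2Cl2, 0 °C
Reagents that add atoms: diiodomethane, ICI
Why: Hydroxyl-directed Simmons–Smith cyclopropanation delivers the methylene from the zinc alkoxide to the alkene face cis to the oxygen, so the carbinol centre fixes both ring-fusion centres (1S,5R).

Step 12
Reactants: 18 (1S,2R,5R)-1-methylbicyclo[3.1.0]hexan-2-ol
Product: 19 (1S,5R)-1-methylbicyclo[3.1.0]hexan-2-one
Conditions: (n-Pr4N)RuO4 (cat.), N-methylmorpholine N-oxide, 4 Å molecular sieves, CH2Cl2, 25 °C
Reagents that add atoms: none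
Why: Ley–Griffith oxidation turns the secondary cyclopropylcarbinol into the ketone under neutral conditions that do not open the cyclopropane.

Step 13
Reactants: 19 (1S,5R)-1-methylbicyclo[3.1.0]hexan-2-one
Product: 23 (1S,5S)-1,3,3-trimethylbicyclo[3.1.0]hexan-2-one, via first potassium enolate 20 (not isolated), via monomethyl ketone 21 (not isolated), via second potassium enolate 22 (not isolated)
Conditions: KOt-Bu (excess), MeI (excess), THF, 0 → 25 °C
Reagents that add atoms: iodomethane, CI
Why: Exhaustive enolate alkylation is regiochemically unambiguous because C3 of 19 is the only enolisable position (C1 is a quaternary cyclopropane carbon), and the two methyl groups become the geminal pair on C1' of the target.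

Step 14
Reactants: 23 (1S,5S)-1,3,3-trimethylbicyclo[3.1.0]hexan-2-one
Product: 24 (1S,5S)-2-ethynyl-1,3,3-trimethylbicyclo[3.1.0]hexan-2-ol (both C2 epimers)
Conditions: HC≡CMgBr, THF, 0 → 40 °C; aq. NH4Cl
Reagents that add atoms: ethynylmagnesium bromide, C#C[Mg]Br
Why: Grignard addition of the small ethynyl nucleophile to the non-enolisable ketone installs C7' and C8', and either configuration of the new carbinol centre is acceptable because it becomes sp2 in step 15.

Step 15
Reactants: 24 (1S,5S)-2-ethynyl-1,3,3-trimethylbicyclo[3.1.0]hexan-2-ol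
Product: 25 (1R)-4-ethynyl-3,5,5-trimethylcyclohex-3-en-1-ol
Conditions: HClO4 (cat.), 1,4-dioxane/H2O, 0 → 25 °C
Reagents that add atoms: water, O
Why: Acid removes the tertiary hydroxyl of 24 as water and leaves a cation at C2 (the later C6') that is propargylic and cyclopropylcarbinylic; water then attacks the ring-fusion carbon C5 (the later C3') from the side opposite to the C1–C5 bond, which breaks and becomes the C5'=C6' double bond (cyclopropylcarbinyl to homoallyl rearrangement). The closest known reactions are the i-steroid rearrangement, the acid hydration of bicyclo[3.1.0]hex-2-yl cations of the thujane type to cyclohex-3-enols and the Julia opening of alkynyl cyclopropyl carbinols to homoallylic enynes. The six-membered ring is closed by ring enlargement: the three- and five-membered rings merge through scission of their shared bond (homoallyl mode), so that the ring C1'–C6' exists for the first time after this step. The one stereocentre, C3', is controlled by the configuration of C5 in 24, since backside attack with inversion should give (R), and both C2 epimers of 24 converge because C2 becomes sp2. The selectivity needed is scission of the fusion bond and not of the external cyclopropane bond, and ring opening and not hydration at the alkyne terminus; the first is secured by the secondary (versus primary) carbon that takes up the nucleophile and by the complete loss of ring strain, the second by the terminal alkyne, whose allenyl form would be a primary vinyl cation. Elimination cannot compete because both neighbours of the cationic carbon are fully substituted, so the only other path is reversible return to 24.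

Step 16
Reactants: 25 (1R)-4-ethynyl-3,5,5-trimethylcyclohex-3-en-1-ol; 26 ethyl but-2-ynoate
Product: 27 ethyl (2E)-5-[(4R)-4-hydroxy-2,6,6-trimethylcyclohex-1-en-1-yl]-3-methylpent-2-en-4-ynoate
Conditions: Pd(OAc)2 (cat.), tris(2,6-dimethoxyphenyl)phosphine (cat.), THF, 25 °C
Reagents that add atoms: none
Why: Palladium-catalysed cross-addition of a terminal alkyne (donor) to an alkynoate (acceptor), a syn hydroalkynylation that puts the alkynyl group on the β-carbon, should give the E-enynoate and thus the 9'E geometry without protection of the alcohol.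

Step 17
Reactants: 27 ethyl (2E)-5-[(4R)-4-hydroxy-2,6,6-trimethylcyclohex-1-en-1-yl]-3-methylpent-2-en-4-ynoate
Product: 28 (1R)-4-[(3E)-5-hydroxy-3-methylpent-3-en-1-yn-1-yl]-3,5,5-trimethylcyclohex-3-en-1-ol
Conditions: i-Bu2AlH, CH2Cl2, −78 → 0 °C; aq. KNaC4H4O6
Reagents that add atoms: none
Why: Aluminium hydride 1,2-reduction of the conjugated ester gives the primary allylic alcohol with retention of the enyne and of the double-bond geometry.

Step 18
Reactants: 28 (1R)-4-[(3E)-5-hydroxy-3-methylpent-3-en-1-yn-1-yl]-3,5,5-trimethylcyclohex-3-en-1-ol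
Product: 29 [(2E)-5-[(4R)-4-hydroxy-2,6,6-trimethylcyclohex-1-en-1-yl]-3-methylpent-2-en-4-yn-1-yl]triphenylphosphonium bromide
Conditions: PPh3·HBr, MeOH, 25 °C
Reagents that add atoms: triphenylphosphine hydrobromide, [PH+](c1ccccc1)(c1ccccc1)c1ccccc1.[Br-]
Why: Triphenylphosphine hydrobromide converts the primary allylic alcohol into the allylic phosphonium salt (acid-promoted substitution at the allylic terminus) while the secondary homoallylic 3'-OH is not ionised.

Step 19
Reactants: 29 [(2E)-5-[(4R)-4-hydroxy-2,6,6-trimethylcyclohex-1-en-1-yl]-3-methylpent-2-en-4-yn-1-yl]triphenylphosphonium bromide; 15 (2E,4E,6E,8E,10E,12E)-2,7,11-trimethyl-13-[(1R,2R,4S)-1,2,4-trihydroxy-2,6,6-trimethylcyclohexyl]trideca-2,4,6,8,10,12-hexaenal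
Product: 32 heteroxanthin (3S,5R,6R,3'R)-7',8'-didehydro-5,6-dihydro-β,β-carotene-3,5,6,3'-tetrol, via ylide 30 (not isolated), via 11'Z isomer 31 (not isolated)
Conditions: NaOMe, MeOH/CH2Cl2, 0 → 25 °C; then EtOAc/heptane, reflux, dark
Reagents that add atoms: none
Why: Wittig reaction of ylide 30 with aldehyde 15 joins the halves at C11'=C12' under basic conditions that the free hydroxyls and the acid-sensitive 5,6-diol tolerate, and the hindered Z isomer 31 should isomerise thermally to the all-E target.

## Compound list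

1 | (4R,6R)-4-hydroxy-2,2,6-trimethylcyclohexan-1-one (actinol) | O=C1[C@H](C)C[C@@H](O)CC1(C)C | starting material
2 | (4R,6R)-4-[(tert-butyldimethylsilyl)oxy]-2,2,6-trimethylcyclohexan-1-one | O=C1[C@H](C)C[C@@H](O[Si](C)(C)C(C)(C)C)CC1(C)C | intermediate
3 | lithium (4R)-4-[(tert-butyldimethylsilyl)oxy]-2,6,6-trimethylcyclohex-1-en-1-olate | [Li+].[O-]C1=C(C)C[C@@H](O[Si](C)(C)C(C)(C)C)CC1(C)C | intermediate (not isolated)
4 | (4R)-4-[(tert-butyldimethylsilyl)oxy]-2,6,6-trimethylcyclohex-1-en-1-yl trifluoromethanesulfonate | O=S(=O)(OC1=C(C)C[C@@H](O[Si](C)(C)C(C)(C)C)CC1(C)C)C(F)(F)F | intermediate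
5 | but-3-en-2-one | CC(=O)C=C | starting material
6 | (3E)-4-[(4R)-4-[(tert-butyldimethylsilyl)oxy]-2,6,6-trimethylcyclohex-1-en-1-yl]but-3-en-2-one | CC(=O)/C=C/C1=C(C)C[C@@H](O[Si](C)(C)C(C)(C)C)CC1(C)C | intermediate
7 | (3E)-4-[(4R)-4-hydroxy-2,6,6-trimethylcyclohex-1-en-1-yl]but-3-en-2-one | CC(=O)/C=C/C1=C(C)C[C@@H](O)CC1(C)C | intermediate
8 | (3E)-4-[(1R,4S,6S)-4-hydroxy-2,2,6-trimethyl-7-oxabicyclo[4.1.0]heptan-1-yl]but-3-en-2-one (epoxide cis to the hydroxyl) | CC(=O)/C=C/[C@]12O[C@@]1(C)C[C@@H](O)CC2(C)C | intermediate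
9 | (3E)-4-[(1R,2R,4S)-1,2,4-trihydroxy-2,6,6-trimethylcyclohexyl]but-3-en-2-one | CC(=O)/C=C/[C@@]1(O)C(C)(C)C[C@H](O)C[C@@]1(C)O | intermediate
10 | (1R,2R,4S)-1-[(1E)-3-hydroxy-3-methylpenta-1,4-dien-1-yl]-2,6,6-trimethylcyclohexane-1,2,4-triol (both side-chain carbinol epimers) | C=CC(C)(O)/C=C/[C@@]1(O)C(C)(C)C[C@H](O)C[C@@]1(C)O | intermediate
11 | [(2E,4E)-3-methyl-5-[(1R,2R,4S)-1,2,4-trihydroxy-2,6,6-trimethylcyclohexyl]penta-2,4-dien-1-yl]triphenylphosphonium bromide | [Br-].C(/C=C(C)/C=C/[C@@]1(O)C(C)(C)C[C@H](O)C[C@@]1(C)O)[P+](c1ccccc1)(c1ccccc1)c1ccccc1 | intermediate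
12 | (2E,4E,6E)-2,7-dimethylocta-2,4,6-trienedial | O=C/C(C)=C/C=C/C=C(C)/C=O | starting material
13 | triphenylphosphonium ylide of 11 | C(/C=C(C)/C=C/[C@@]1(O)C(C)(C)C[C@H](O)C[C@@]1(C)O)=P(c1ccccc1)(c1ccccc1)c1ccccc1 | intermediate (not isolated)
14 | (2E,4E,6E,8Z,10E,12E)-2,7,11-trimethyl-13-[(1R,2R,4S)-1,2,4-trihydroxy-2,6,6-trimethylcyclohexyl]trideca-2,4,6,8,10,12-hexaenal | O=C/C(C)=C/C=C/C=C(C)/C=C\C=C(C)\C=C\[C@@]1(O)C(C)(C)C[C@H](O)C[C@@]1(C)O | intermediate (not isolated)
15 | (2E,4E,6E,8E,10E,12E)-2,7,11-trimethyl-13-[(1R,2R,4S)-1,2,4-trihydroxy-2,6,6-trimethylcyclohexyl]trideca-2,4,6,8,10,12-hexaenal | O=C/C(C)=C/C=C/C=C(C)/C=C/C=C(C)/C=C/[C@@]1(O)C(C)(C)C[C@H](O)C[C@@]1(C)O | intermediate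
16 | 2-methylcyclopent-2-en-1-one | CC1=CCCC1=O | starting material
17 | (1R)-2-methylcyclopent-2-en-1-ol | O[C@@H]1CCC=C1C | intermediate
18 | (1S,2R,5R)-1-methylbicyclo[3.1.0]hexan-2-ol (hydroxyl cis to the cyclopropane methylene) | O[C@@H]1CC[C@@H]2C[C@]12C | intermediate
19 | (1S,5R)-1-methylbicyclo[3.1.0]hexan-2-one | O=C1CC[C@@H]2C[C@]12C | intermediate
20 | potassium 1-methylbicyclo[3.1.0]hex-2-en-2-olate (enolate of 19, ring-fusion centres as in 19) | [K+].[O-]C1=CC[C@@H]2C[C@]12C | intermediate (not isolated)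
21 | (1S,5R)-1,3-dimethylbicyclo[3.1.0]hexan-2-one (both C3 epimers) | O=C1C(C)C[C@@H]2C[C@]12C | intermediate (not isolated)
22 | potassium 1,3-dimethylbicyclo[3.1.0]hex-2-en-2-olate (enolate of 21, ring-fusion centres as in 19) | [K+].[O-]C1=C(C)C[C@@H]2C[C@]12C | intermediate (not isolated)
23 | (1S,5S)-1,3,3-trimethylbicyclo[3.1.0]hexan-2-one | O=C1C(C)(C)C[C@@H]2C[C@]12C | intermediate
24 | (1S,5S)-2-ethynyl-1,3,3-trimethylbicyclo[3.1.0]hexan-2-ol (both C2 epimers) | C#CC1(O)C(C)(C)C[C@@H]2C[C@]12C | intermediate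
25 | (1R)-4-ethynyl-3,5,5-trimethylcyclohex-3-en-1-ol | CC1=C(C#C)C(C)(C)C[C@H](O)C1 | intermediate
26 | ethyl but-2-ynoate | CC#CC(=O)OCC | starting material
27 | ethyl (2E)-5-[(4R)-4-hydroxy-2,6,6-trimethylcyclohex-1-en-1-yl]-3-methylpent-2-en-4-ynoate | CC1=C(C#C/C(C)=C/C(=O)OCC)C(C)(C)C[C@H](O)C1 | intermediate
28 | (1R)-4-[(3E)-5-hydroxy-3-methylpent-3-en-1-yn-1-yl]-3,5,5-trimethylcyclohex-3-en-1-ol | CC1=C(C#C/C(C)=C/CO)C(C)(C)C[C@H](O)C1 | intermediate
29 | [(2E)-5-[(4R)-4-hydroxy-2,6,6-trimethylcyclohex-1-en-1-yl]-3-methylpent-2-en-4-yn-1-yl]triphenylphosphonium bromide | CC1=C(C#C/C(C)=C/C[P+](c2ccccc2)(c2ccccc2)c2ccccc2)C(C)(C)C[C@H](O)C1.[Br-] | intermediate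
30 | triphenylphosphonium ylide of 29 | CC1=C(C#C/C(C)=C/C=P(c2ccccc2)(c2ccccc2)c2ccccc2)C(C)(C)C[C@H](O)C1 | intermediate (not isolated)
31 | (11'Z)-heteroxanthin | CC1=C(C#C\C(C)=C\C=C/C(C)=C/C=C/C=C(C)/C=C/C=C(C)/C=C/[C@@]2(O)C(C)(C)C[C@H](O)C[C@@]2(C)O)C(C)(C)C[C@H](O)C1 | intermediate (not isolated)
32 | heteroxanthin, (3S,5R,6R,3'R)-7',8'-didehydro-5,6-dihydro-β,β-carotene-3,5,6,3'-tetrol | CC1=C(C#C/C(C)=C/C=C/C(C)=C/C=C/C=C(C)/C=C/C=C(C)/C=C/[C@@]2(O)C(C)(C)C[C@H](O)C[C@@]2(C)O)C(C)(C)C[C@H](O)C1 | target

## Step count and risks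

Total step count: 19 (steps 1–9 build fragment A and extend it to 15, steps 10–18 build fragment B, step 19 joins them).

Longest linear sequence: 10 steps (16 to 32 through steps 10–19; the sequence 1 to 32 through steps 1–9 and 19 is equally long).

Steps most likely to fail:

Step 15. The cation may be lost through scission of the external cyclopropane bond (water entering at the methylene carbon and leaving a cyclopentene), or through hydration at the alkyne terminus followed by tautomerisation (Meyer–Schuster type). An opening with too much free-cation character would also erode the inversion at C3'. The fallback uses known chemistry, sets out from 4 and comes back at 25, and takes ring B from 1 instead of building it. Sonogashira coupling of 4 with ethynyltrimethylsilane (PdCl2(PPh3)2, CuI, Et3N, DMF, 50 °C) should give tert-butyldimethyl{[(1R)-3,5,5-trimethyl-4-[(trimethylsilyl)ethynyl]cyclohex-3-en-1-yl]oxy}silane F1. Treatment of F1 with n-Bu4NF in THF should then remove both silyl groups and give 25.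

Step 8. Ionisation in acid places positive charge next to the tertiary 6-hydroxyl, so a 1,2-shift of a ring carbon (semipinacol ring enlargement) or loss of the 6-hydroxyl may compete with capture by the phosphine, and the C9 geometry may not settle cleanly. The fallback avoids acid, sets out from 9 and comes back at 11. A Horner–Wadsworth–Emmons reaction of 9 with triethyl phosphonoacetate (NaH in excess, THF) should give, after removal of the minor 2Z isomer, ethyl (2E,4E)-3-methyl-5-[(1R,2R,4S)-1,2,4-trihydroxy-2,6,6-trimethylcyclohexyl]penta-2,4-dienoate F2. Reduction with i-Bu2AlH would give (1R,2R,4S)-1-[(1E,3E)-5-hydroxy-3-methylpenta-1,3-dien-1-yl]-2,6,6-trimethylcyclohexane-1,2,4-triol F3. Appel bromination of the primary allylic alcohol (CBr4, PPh3, CH2Cl2, 0 °C) would give (1R,2R,4S)-1-[(1E,3E)-5-bromo-3-methylpenta-1,3-dien-1-yl]-2,6,6-trimethylcyclohexane-1,2,4-triol F4, and PPh3 in MeCN should convert F4 into 11.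

Step 3. Insertion of the alkene into the hindered, tetrasubstituted alkenylpalladium species may be slow, so that reduction or hydrolysis of the triflate and polymerisation of the enone take over. The fallback sets out from 4 and comes back at 6. Palladium-catalysed reductive carbonylation of 4 (Pd(OAc)2, 1,3-bis(diphenylphosphino)propane, CO, Et3SiH, Et3N, DMF) should give (4R)-4-[(tert-butyldimethylsilyl)oxy]-2,6,6-trimethylcyclohex-1-ene-1-carbaldehyde F5. A Horner–Wadsworth–Emmons reaction of F5 with diethyl (2-oxopropyl)phosphonate (NaH, THF) should then give 6.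

Further compounds

F1 | step 15 | tert-butyldimethyl{[(1R)-3,5,5-trimethyl-4-[(trimethylsilyl)ethynyl]cyclohex-3-en-1-yl]oxy}silane | CC1=C(C#C[Si](C)(C)C)C(C)(C)C[C@H](O[Si](C)(C)C(C)(C)C)C1
F2 | step 8 | ethyl (2E,4E)-3-methyl-5-[(1R,2R,4S)-1,2,4-trihydroxy-2,6,6-trimethylcyclohexyl]penta-2,4-dienoate | CCOC(=O)/C=C(C)/C=C/[C@@]1(O)C(C)(C)C[C@H](O)C[C@@]1(C)O
F3 | step 8 | (1R,2R,4S)-1-[(1E,3E)-5-hydroxy-3-methylpenta-1,3-dien-1-yl]-2,6,6-trimethylcyclohexane-1,2,4-triol | OC/C=C(C)/C=C/[C@@]1(O)C(C)(C)C[C@H](O)C[C@@]1(C)O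
F4 | step 8 | (1R,2R,4S)-1-[(1E,3E)-5-bromo-3-methylpenta-1,3-dien-1-yl]-2,6,6-trimethylcyclohexane-1,2,4-triol | BrC/C=C(C)/C=C/[C@@]1(O)C(C)(C)C[C@H](O)C[C@@]1(C)O
F5 | step 3 | (4R)-4-[(tert-butyldimethylsilyl)oxy]-2,6,6-trimethylcyclohex-1-ene-1-carbaldehyde | O=CC1=C(C)C[C@@H](O[Si](C)(C)C(C)(C)C)CC1(C)C
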